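The route rests on disconnecting ring A from ring B at C1–C10 and C4=C5, and the side chain at C9–C11 (labdane numbering). The key step exploits the adjacent C9 and C10 stereocentres of ring B, where the C9 chain lies trans to C1 and cis to the C10 methyl. A copper-catalysed Grignard 1,4-addition to a cyclohexenone, Michael capture of the resulting C10 enolate by an α-silyl vinyl ketone and aldol closure create both centres, three C–C bonds and ring A in one flask. The precursor is (S)-4-(tert-butyldimethylsilyloxy)-2-methylcyclohex-2-en-1-one, whose silyloxy carbon becomes C8 and later carries the C6=C7/C8=C17 diene.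

Key step: step 7

Remarks
- Positions are given in labdane numbering: C17 is the methylene carbon on C8, C18 the oxygenated carbon on C4, C19 the methyl on C4, C20 the methyl on C10.
- Assumption: the (R,R)-amide of step 1 is taken to give the (S)-enol silane, by analogy with other 4-substituted cyclohexanones; if the sense is opposite, the (S,S)-amine is used.
- Assumption: step 1 should give high but not complete enantiomeric purity, to be completed by recrystallisation of a solid intermediate or by chiral chromatography of 5.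
- Design change: the side-chain ketone is masked as the 5,5-dimethyl-1,3-dioxane ketal, because the Grignard reagent of the corresponding dioxolane decomposes near room temperature by attack of the C–Mg bond on the ketal, whereas the dioxane reagent is stable; bromide 11 is commercial.

Step 1
Reactants: 1 4-(tert-butyldimethylsilyloxy)cyclohexanone
Product: 2 (S)-4-(tert-butyldimethylsilyloxy)-1-(trimethylsilyloxy)cyclohex-1-ene
Conditions: (R,R)-bis(1-phenylethyl)amine, n-BuLi, THF, −78 °C; Me3SiCl, then 1, −100 → −78 °C; Et3N, aq. NaHCO3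
Reagents that add atoms: chlorotrimethylsilane, C[Si](C)(C)Cl
Why: Enantioselective deprotonation of a prochiral 4-substituted cyclohexanone by a chiral lithium amide with in situ silylation (chiral-base desymmetrisation): the amide removes one of the two enantiotopic axial α-hydrogens, so the silyloxy-bearing carbon becomes the (S) stereocentre.

Step 2
Reactants: 2 (S)-4-(tert-butyldimethylsilyloxy)-1-(trimethylsilyloxy)cyclohex-1-ene
Product: 3 (S)-4-(tert-butyldimethylsilyloxy)cyclohex-2-en-1-one
Conditions: Pd(OAc)2 (10 mol%), O2 (1 atm), DMSO, 25 °C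
Reagents that add atoms: none
Why: Saegusa–Ito oxidation: the palladium enolate formed from the enol silane undergoes β-hydride elimination, which places the double bond on the side fixed in step 1 and leaves the stereocentre untouched.

Step 3
Reactants: 3 (S)-4-(tert-butyldimethylsilyloxy)cyclohex-2-en-1-one
Product: 4 (S)-4-(tert-butyldimethylsilyloxy)-2-iodocyclohex-2-en-1-one
Conditions: I2, pyridine, CH2Cl2, 0 → 25 °C
Reagents that add atoms: iodine, II
Why: α-Iodination of an enone by reversible conjugate addition of pyridine, iodination of the enolate and loss of pyridine (addition–elimination), which puts iodine on C2 without touching the C4 stereocentre.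

Step 4
Reactants: 4 (S)-4-(tert-butyldimethylsilyloxy)-2-iodocyclohex-2-en-1-one
Product: 5 (S)-4-(tert-butyldimethylsilyloxy)-2-methylcyclohex-2-en-1-one
Conditions: Me4Sn, Pd2(dba)3 (2.5 mol%, zerovalent palladium), AsPh3, CuI, NMP, 70 °C
Reagents that add atoms: tetramethyltin, C[Sn](C)(C)C
Why: Stille cross-coupling of an α-iodoenone (oxidative addition, methyl transfer from tin, reductive elimination) under neutral conditions, which avoids γ-deprotonation and so preserves the silyloxy stereocentre.

Step 5
Reactants: 6 (1-bromoethenyl)trimethylsilane; 7 propanal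
Product: 9 2-(trimethylsilyl)pent-1-en-3-ol (racemic), via vinyl Grignard reagent 8 (not isolated)
Conditions: Mg, THF, reflux; 7, 0 °C; aq. NH4Cl
Reagents that add atoms: none
Why: Grignard addition of the α-silylvinyl magnesium reagent to an aldehyde; the new carbinol centre is racemic and is removed in step 6.

Step 6
Reactants: 9 2-(trimethylsilyl)pent-1-en-3-ol
Product: 10 2-(trimethylsilyl)pent-1-en-3-one
Conditions: Dess–Martin periodinane, pyridine, CH2Cl2, 0 → 25 °C
Reagents that add atoms: none
Why: Dess–Martin oxidation of a secondary allylic alcohol under buffered, non-nucleophilic conditions that leave the vinylsilane and the polymerisable enone intact.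

Step 7
Reactants: 5 (S)-4-(tert-butyldimethylsilyloxy)-2-methylcyclohex-2-en-1-one; 10 2-(trimethylsilyl)pent-1-en-3-one; 11 2-(2-bromoethyl)-2,5,5-trimethyl-1,3-dioxane
Product: 16 bicyclic enone (C3 ketone with C4=C5; C8 silyl ether; C9 ketal chain; C10 methyl; 8S,9S,10S), via Grignard reagent 12 (not isolated), via magnesium enolate 13 (not isolated), via silyl diketone 14 (not isolated), via diketone 15 (not isolated)
Conditions: 11, Mg, THF, 20–25 °C; CuBr·SMe2 (10 mol%), THF, −40 °C, then 5, −40 → −20 °C; 10, −78 → −20 °C; KOH, MeOH, 0 → 50 °C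
Reagents that add atoms: none
Why: Grignard reagent 12 transmetalates to a monovalent copper alkyl that adds 1,4 to enone 5 at C9, the resulting regiodefined magnesium enolate 13 attacks the terminal carbon of silyl vinyl ketone 10 through C10 (Michael addition) to give 14, and methanolic KOH then cleaves the C–Si bond (15) and condenses the ethyl ketone onto the C5 carbonyl. The closest known reaction type is the conjugate addition–annulation of cuprate-derived enolates with α-silyl vinyl ketones, a variant of the Robinson annulation. Ring A closes by a 6-(enolendo)-exo-trig aldol addition followed by dehydration to the C4=C5 enone. C9 is set by delivery of the alkyl group to the enone face opposite the C8 silyl ether, as is general for 4-silyloxycyclohexenones, and C10 by attack of 10 on the enolate face opposite the C9 chain, which lies pseudoaxial to escape allylic strain with the C10 methyl, so that the chain ends trans to C1 and cis to C20. The step needs one enolate regioisomer and two anti facial selectivities: the first is fixed by the conjugate addition and protected by the silyl group of 10, which suppresses proton exchange and polymerisation, and the second by the two ring substituents.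

Step 8
Reactants: 16 bicyclic enone
Product: 18 hydroxymethyl ketone (C3 ketone; C4 bearing axial CH3 and equatorial CH2OH; trans ring fusion; 4S,5S,8S,9S,10R), via lithium enolate 17 (not isolated)
Conditions: Li, liquid NH3/THF, t-BuOH (1 equiv), −78 → −33 °C; evaporate NH3; THF, CH2O (gas, from paraformaldehyde), −78 °C; NH4Cl
Reagents that add atoms: formaldehyde, C=O
Why: Dissolving-metal reduction of the enone with reductive alkylation: the C5 hydrogen is delivered axially, trans to the C10 methyl, and the regiodefined C3–C4 lithium enolate 17 is hydroxymethylated at C4 from the face opposite the axial C10 methyl, so that CH2OH ends equatorial and trans to C20.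

Step 9
Reactants: 18 hydroxymethyl ketone
Product: 19 THP ether of 18 (both epimers at the acetal carbon)
Conditions: 3,4-dihydro-2H-pyran, PPTS (10 mol%), CH2Cl2, 25 °C
Reagents that add atoms: 3,4-dihydro-2H-pyran, C1=COCCC1
Why: Acid-catalysed addition of the alcohol to the enol ether (tetrahydropyranylation) blocks retro-aldol loss of formaldehyde in the basic steps that follow, while the ketal and silyl ether survive anhydrous catalytic acid; the acetal centre is removed in step 15.

Step 10
Reactants: 19 THP ether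
Product: 20 C8 alcohol (C3 ketone, C18 THP ether; 4S,5S,8S,9S,10R)
Conditions: Bu4NF, THF, 25 → 50 °C
Reagents that add atoms: none
Why: Fluoride cleavage of the silyl ether; acetal and ketal are inert, and the β-alkoxy ketone cannot eliminate because C4 is quaternary.

Step 11
Reactants: 20 C8 alcohol
Product: 21 C3-deoxy alcohol (C3 methylene, C8 hydroxyl; 4S,5S,8S,9S,10R)
Conditions: N2H4·H2O, KOH, diethylene glycol, 130 °C, then 200 °C
Reagents that add atoms: none
Why: Wolff–Kishner reduction (Huang-Minlon modification) of a hindered ring ketone through its hydrazone; the only enolisable position, C2, carries no stereocentre, and the alcohol, acetal and ketal tolerate hot alkali.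

Step 12
Reactants: 21 C3-deoxy alcohol
Product: 22 C8 ketone (4S,5S,9S,10R)
Conditions: Dess–Martin periodinane, pyridine, CH2Cl2, 25 °C
Reagents that add atoms: none
Why: Dess–Martin oxidation of the secondary alcohol under buffered conditions; the C9 chain is already equatorial, so the adjacent stereocentre has no drive to epimerise.

Step 13
Reactants: 22 C8 ketone
Product: 24 ring-B enone (C6=C7, C8 ketone; 4S,5S,9S,10R), via lithium enolate 23 (not isolated)
Conditions: LiN(i-Pr)2, THF, −78 °C; N-tert-butylbenzenesulfinimidoyl chloride, −78 °C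
Reagents that add atoms: none
Why: Mukaiyama dehydrogenation: kinetic deprotonation occurs at the C7 methylene (C9 is tertiary and shielded by quaternary C10), the enolate is sulfenylated at C7 and syn elimination toward C6 gives the enone at low temperature without touching C9.

Step 14
Reactants: 24 ring-B enone
Product: 25 exocyclic diene (C6=C7, C8=C17; THP ether and ketal retained; 4S,5S,9R,10S)
Conditions: Zn, CH2Br2, TiCl4, THF (reagent formed beforehand); CH2Cl2, 0 → 25 °C
Reagents that add atoms: dibromomethane, BrCBr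
Why: Takai–Lombardo methylenation: the non-basic zinc–titanium methylene reagent adds 1,2 to the hindered, enolisable C8 carbonyl and eliminates the oxygen to titanium, so C9 and C5 keep their configuration.

Step 15
Reactants: 25 exocyclic diene
Product: 26 keto alcohol (C13 methyl ketone, C18 hydroxyl, diene; 4S,5S,9R,10S)
Conditions: AcOH/THF/H2O (3:1:1), 45 °C
Reagents that add atoms: water, O
Why: Mild aqueous acid hydrolysis cleaves the tetrahydropyranyl acetal and the ketone ketal in one operation, at an acidity too low to protonate and isomerise the conjugated diene.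

Step 16
Reactants: 26 keto alcohol; 27 trimethyl phosphonoacetate
Product: 28 hydroxy (E)-enoate (4S,5S,9R,10S,13E)
Conditions: 27 (3 equiv), NaH (2.5 equiv), THF, 0 → 45 °C
Reagents that add atoms: none
Why: Horner–Wadsworth–Emmons olefination of the methyl ketone, in which reversible addition of the stabilised phosphonate anion should favour the E-olefin (C12 chain trans to the ester), any Z isomer being removed by chromatography; the neopentyl alcohol is too weak an acid to be deprotonated by the phosphonate anion.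

Step 17
Reactants: 28 hydroxy (E)-enoate
Product: 29 target, methyl 18-acetoxy-ent-labda-6,8(17),13E-trien-15-oate (4S,5S,9R,10S)
Conditions: Ac2O, pyridine, DMAP (cat.), CH2Cl2, 25 °C
Reagents that add atoms: acetic anhydride, CC(=O)OC(C)=O
Why: Nucleophile-catalysed acetylation of the primary alcohol, a mild final step that touches neither the diene nor the enoate.

Compound list
1 | 4-[(tert-butyldimethylsilyl)oxy]cyclohexan-1-one | CC(C)(C)[Si](C)(C)OC1CCC(=O)CC1 | starting material
2 | tert-butyldimethyl({(1S)-4-[(trimethylsilyl)oxy]cyclohex-3-en-1-yl}oxy)silane | [C@H]1(O[Si](C)(C)C(C)(C)C)CCC(O[Si](C)(C)C)=CC1 | intermediate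
3 | (4S)-4-[(tert-butyldimethylsilyl)oxy]cyclohex-2-en-1-one | [C@H]1(O[Si](C)(C)C(C)(C)C)CCC(=O)C=C1 | intermediate
4 | (4S)-4-[(tert-butyldimethylsilyl)oxy]-2-iodocyclohex-2-en-1-one | [C@H]1(O[Si](C)(C)C(C)(C)C)CCC(=O)C(I)=C1 | intermediate
5 | (4S)-4-[(tert-butyldimethylsilyl)oxy]-2-methylcyclohex-2-en-1-one | [C@H]1(O[Si](C)(C)C(C)(C)C)CCC(=O)C(C)=C1 | intermediate
6 | (1-bromoethenyl)trimethylsilane | C=C(Br)[Si](C)(C)C | starting material
7 | propanal | CCC=O | starting material
8 | bromo[1-(trimethylsilyl)ethenyl]magnesium | C=C([Mg]Br)[Si](C)(C)C | intermediate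
9 | 2-(trimethylsilyl)pent-1-en-3-ol (racemic) | CCC(O)C(=C)[Si](C)(C)C | intermediate
10 | 2-(trimethylsilyl)pent-1-en-3-one | CCC(=O)C(=C)[Si](C)(C)C | intermediate
11 | 2-(2-bromoethyl)-2,5,5-trimethyl-1,3-dioxane | CC1(CCBr)OCC(C)(C)CO1 | starting material
12 | bromo[2-(2,5,5-trimethyl-1,3-dioxan-2-yl)ethyl]magnesium | CC1(CC[Mg]Br)OCC(C)(C)CO1 | intermediate
13 | bromomagnesium (3S,4S)-4-[(tert-butyldimethylsilyl)oxy]-2-methyl-3-[2-(2,5,5-trimethyl-1,3-dioxan-2-yl)ethyl]cyclohex-1-en-1-olate | CC(C)(C)[Si](C)(C)O[C@H]1CCC(O[Mg]Br)=C(C)[C@@H]1CCC1(C)OCC(C)(C)CO1 | intermediate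
14 | (2S,3S,4S)-4-[(tert-butyldimethylsilyl)oxy]-2-methyl-2-[3-oxo-2-(trimethylsilyl)pentyl]-3-[2-(2,5,5-trimethyl-1,3-dioxan-2-yl)ethyl]cyclohexan-1-one (both epimers at the silyl-bearing carbon; present as its magnesium enolate) | CC(C)(C)[Si](C)(C)O[C@H]1CCC(=O)[C@@](C)(CC(C(=O)CC)[Si](C)(C)C)[C@@H]1CCC1(C)OCC(C)(C)CO1 | intermediate
15 | (2S,3S,4S)-4-[(tert-butyldimethylsilyl)oxy]-2-methyl-2-(3-oxopentyl)-3-[2-(2,5,5-trimethyl-1,3-dioxan-2-yl)ethyl]cyclohexan-1-one | CC(C)(C)[Si](C)(C)O[C@H]1CCC(=O)[C@@](C)(CCC(=O)CC)[C@@H]1CCC1(C)OCC(C)(C)CO1 | intermediate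
16 | (4aS,5S,6S)-6-[(tert-butyldimethylsilyl)oxy]-1,4a-dimethyl-5-[2-(2,5,5-trimethyl-1,3-dioxan-2-yl)ethyl]-4,4a,5,6,7,8-hexahydronaphthalen-2(3H)-one | CC(C)(C)[Si](C)(C)O[C@H]1CCC2=C(C)C(=O)CC[C@@]2(C)[C@@H]1CCC1(C)OCC(C)(C)CO1 | intermediate
17 | lithium (4aR,5S,6S,8aS)-6-[(tert-butyldimethylsilyl)oxy]-1,4a-dimethyl-5-[2-(2,5,5-trimethyl-1,3-dioxan-2-yl)ethyl]-3,4,4a,5,6,7,8,8a-octahydronaphthalen-2-olate | CC(C)(C)[Si](C)(C)O[C@H]1CC[C@@H]2C(C)=C(O[Li])CC[C@@]2(C)[C@@H]1CCC1(C)OCC(C)(C)CO1 | intermediate
18 | (1S,4aR,5S,6S,8aS)-6-[(tert-butyldimethylsilyl)oxy]-1-(hydroxymethyl)-1,4a-dimethyl-5-[2-(2,5,5-trimethyl-1,3-dioxan-2-yl)ethyl]octahydronaphthalen-2(1H)-one | CC(C)(C)[Si](C)(C)O[C@H]1CC[C@@H]2[C@@](C)(CO)C(=O)CC[C@@]2(C)[C@@H]1CCC1(C)OCC(C)(C)CO1 | intermediate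
19 | (1S,4aR,5S,6S,8aS)-6-[(tert-butyldimethylsilyl)oxy]-1,4a-dimethyl-1-[(tetrahydro-2H-pyran-2-yloxy)methyl]-5-[2-(2,5,5-trimethyl-1,3-dioxan-2-yl)ethyl]octahydronaphthalen-2(1H)-one (both acetal epimers) | CC(C)(C)[Si](C)(C)O[C@H]1CC[C@@H]2[C@@](C)(COC3CCCCO3)C(=O)CC[C@@]2(C)[C@@H]1CCC1(C)OCC(C)(C)CO1 | intermediate
20 | (1S,4aR,5S,6S,8aS)-6-hydroxy-1,4a-dimethyl-1-[(tetrahydro-2H-pyran-2-yloxy)methyl]-5-[2-(2,5,5-trimethyl-1,3-dioxan-2-yl)ethyl]octahydronaphthalen-2(1H)-one (both acetal epimers) | O[C@H]1CC[C@@H]2[C@@](C)(COC3CCCCO3)C(=O)CC[C@@]2(C)[C@@H]1CCC1(C)OCC(C)(C)CO1 | intermediate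
21 | (1S,2S,4aS,5S,8aR)-5,8a-dimethyl-5-[(tetrahydro-2H-pyran-2-yloxy)methyl]-1-[2-(2,5,5-trimethyl-1,3-dioxan-2-yl)ethyl]decahydronaphthalen-2-ol (both acetal epimers) | O[C@H]1CC[C@@H]2[C@@](C)(COC3CCCCO3)CCC[C@@]2(C)[C@@H]1CCC1(C)OCC(C)(C)CO1 | intermediate
22 | (1S,4aS,5S,8aR)-5,8a-dimethyl-5-[(tetrahydro-2H-pyran-2-yloxy)methyl]-1-[2-(2,5,5-trimethyl-1,3-dioxan-2-yl)ethyl]octahydronaphthalen-2(1H)-one (both acetal epimers) | O=C1CC[C@@H]2[C@@](C)(COC3CCCCO3)CCC[C@@]2(C)[C@@H]1CCC1(C)OCC(C)(C)CO1 | intermediate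
23 | lithium (1S,4aS,5S,8aR)-5,8a-dimethyl-5-[(tetrahydro-2H-pyran-2-yloxy)methyl]-1-[2-(2,5,5-trimethyl-1,3-dioxan-2-yl)ethyl]-1,4,4a,5,6,7,8,8a-octahydronaphthalen-2-olate | [Li]OC1=CC[C@@H]2[C@@](C)(COC3CCCCO3)CCC[C@@]2(C)[C@@H]1CCC1(C)OCC(C)(C)CO1 | intermediate
24 | (1S,4aS,5S,8aR)-5,8a-dimethyl-5-[(tetrahydro-2H-pyran-2-yloxy)methyl]-1-[2-(2,5,5-trimethyl-1,3-dioxan-2-yl)ethyl]-4a,5,6,7,8,8a-hexahydronaphthalen-2(1H)-one (both acetal epimers) | O=C1C=C[C@@H]2[C@@](C)(COC3CCCCO3)CCC[C@@]2(C)[C@@H]1CCC1(C)OCC(C)(C)CO1 | intermediate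
25 | 2-{2-[(1R,4aS,5S,8aS)-5,8a-dimethyl-2-methylidene-5-[(tetrahydro-2H-pyran-2-yloxy)methyl]-1,2,4a,5,6,7,8,8a-octahydronaphthalen-1-yl]ethyl}-2,5,5-trimethyl-1,3-dioxane (both acetal epimers) | C=C1C=C[C@@H]2[C@@](C)(COC3CCCCO3)CCC[C@@]2(C)[C@@H]1CCC1(C)OCC(C)(C)CO1 | intermediate
26 | 4-[(1R,4aS,5S,8aS)-5-(hydroxymethyl)-5,8a-dimethyl-2-methylidene-1,2,4a,5,6,7,8,8a-octahydronaphthalen-1-yl]butan-2-one | C=C1C=C[C@@H]2[C@@](C)(CO)CCC[C@@]2(C)[C@@H]1CCC(C)=O | intermediate
27 | methyl 2-(dimethoxyphosphoryl)acetate (trimethyl phosphonoacetate) | COC(=O)CP(=O)(OC)OC | starting material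
28 | methyl (2E)-5-[(1R,4aS,5S,8aS)-5-(hydroxymethyl)-5,8a-dimethyl-2-methylidene-1,2,4a,5,6,7,8,8a-octahydronaphthalen-1-yl]-3-methylpent-2-enoate | C=C1C=C[C@@H]2[C@@](C)(CO)CCC[C@@]2(C)[C@@H]1CC/C(C)=C/C(=O)OC | intermediate
29 | methyl (2E)-5-[(1R,4aS,5S,8aS)-5-(acetoxymethyl)-5,8a-dimethyl-2-methylidene-1,2,4a,5,6,7,8,8a-octahydronaphthalen-1-yl]-3-methylpent-2-enoate | C=C1C=C[C@@H]2[C@@](C)(COC(C)=O)CCC[C@@]2(C)[C@@H]1CC/C(C)=C/C(=O)OC | target

Total step count: 17.
Longest linear sequence: 15 steps (steps 1–4 and 7–17, from 1 to 29); steps 5 and 6 form the side branch to 10.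

Steps most likely to fail

Step 7. The capture of enolate 13 may be incomplete or unselective: proton transfer between 13 and the Michael adduct, anionic polymerisation of 10, or erosion of the facial preference at C10 because the incoming acceptor passes the axial C8 silyl ether. The fallback sets out from 5 and comes back at 15. The copper-catalysed addition of 12 to 5 is quenched with aqueous NH4Cl and the ketone (2RS,3S,4S)-4-[(tert-butyldimethylsilyl)oxy]-2-methyl-3-[2-(2,5,5-trimethyl-1,3-dioxan-2-yl)ethyl]cyclohexan-1-one F1 is isolated. F1 is then annulated in the classical Robinson manner: under catalytic KOH in EtOH at 0 °C its more substituted, thermodynamic enolate adds to commercial pent-1-en-3-one to give diketone 15, which KOH/MeOH closes to 16 as in step 7. The equilibrating conditions should again place the new bond at C10 trans to the C9 chain, as in related 2,3-disubstituted cyclohexanone annulations.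

Step 8. Enolate 17 may be quenched by proton transfer (ammonia, tert-butoxide, polymerising formaldehyde) before the C–C bond forms, leaving the simply reduced ketone. The fallback sets out from 16 and comes back at 18. After the Li/NH3 reduction the enolate is trapped with Me3SiCl/Et3N and isolated as the silyl enol ether (4aR,5S,6S,8aS)-6-[(tert-butyldimethylsilyl)oxy]-1,4a-dimethyl-2-[(trimethylsilyl)oxy]-5-[2-(2,5,5-trimethyl-1,3-dioxan-2-yl)ethyl]-3,4,4a,5,6,7,8,8a-octahydronaphthalene F2. F2 is hydroxymethylated in a Lewis-acid Mukaiyama aldol reaction with aqueous formaldehyde and catalytic Yb(OTf)3 in THF/H2O at 0 → 25 °C. This replaces the basic enolate by a neutral enol ether that cannot be lost to proton transfer, and the approach to C4 should again be opposite the C10 methyl; the ketal would have to survive the aqueous Lewis acid.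

Step 14. The Lewis-acidic zinc and titanium halides may open the tetrahydropyranyl acetal or the ketal (a freed methyl ketone would then be methylenated as well), or addition to the hindered C8 carbonyl may stall. The fallback sets out from 24 and comes back at 25, using a two-stage Peterson olefination free of acid. Me3SiCH2Li with CeCl3 in THF at −78 °C adds 1,2 to the enone to give the β-hydroxysilane (1S,4aS,5S,8aR)-5,8a-dimethyl-5-[(tetrahydro-2H-pyran-2-yloxy)methyl]-1-[2-(2,5,5-trimethyl-1,3-dioxan-2-yl)ethyl]-2-[(trimethylsilyl)methyl]-1,2,4a,5,6,7,8,8a-octahydronaphthalen-2-ol F3, as a mixture at the carbinol carbon. KH in THF at 0 → 25 °C then eliminates silanolate from both epimers to give diene 25.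

Further compounds
F1 | step 7 | (2RS,3S,4S)-4-[(tert-butyldimethylsilyl)oxy]-2-methyl-3-[2-(2,5,5-trimethyl-1,3-dioxan-2-yl)ethyl]cyclohexan-1-one | CC(C)(C)[Si](C)(C)O[C@H]1CCC(=O)C(C)[C@@H]1CCC1(C)OCC(C)(C)CO1
F2 | step 8 | (4aR,5S,6S,8aS)-6-[(tert-butyldimethylsilyl)oxy]-1,4a-dimethyl-2-[(trimethylsilyl)oxy]-5-[2-(2,5,5-trimethyl-1,3-dioxan-2-yl)ethyl]-3,4,4a,5,6,7,8,8a-octahydronaphthalene | CC(C)(C)[Si](C)(C)O[C@H]1CC[C@@H]2C(C)=C(O[Si](C)(C)C)CC[C@@]2(C)[C@@H]1CCC1(C)OCC(C)(C)CO1
F3 | step 14 | (1S,4aS,5S,8aR)-5,8a-dimethyl-5-[(tetrahydro-2H-pyran-2-yloxy)methyl]-1-[2-(2,5,5-trimethyl-1,3-dioxan-2-yl)ethyl]-2-[(trimethylsilyl)methyl]-1,2,4a,5,6,7,8,8a-octahydronaphthalen-2-ol (both carbinol epimers) | C[Si](C)(C)CC1(O)C=C[C@@H]2[C@@](C)(COC3CCCCO3)CCC[C@@]2(C)[C@@H]1CCC1(C)OCC(C)(C)CO1
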